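**Strategy.** The route rests on building ring C (O1, C2, C3, C4, C4a, C8a) of the epicatechin gallate units by a semipinacol ring expansion. In a 2-aryl-3-hydroxy-2,3-dihydrobenzofuran-3-ylmethyl mesylate the ring A carbon C4a, flanked by the oxygens at C5, C7 and C8a, migrates from C3 to the exocyclic CH2, which becomes C4, while the carbinol becomes the C3 ketone. The precursor comes from a benzofuran-2,3-dione by sulfur ylide epoxidation and methanolysis. Dynamic kinetic hydrogenation then sets C2 and C3, C4 is activated and O3 galloylated, and this one electrophile is coupled twice (to benzylated catechin, then to the resulting dimer) before global hydrogenolysis.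

Key step: step 5

Assumption: in step 6 the catalyst antipode that delivers the (2R,3R) alcohol is used, written provisionally as (S)/(S); compounds 1 and 4 are taken as catalogue compounds, and flavan numbering is used for all chroman units.

**Step 1**
Reactants: 1 3,5-bis(benzyloxy)phenol
Product: 3 4,6-bis(benzyloxy)benzofuran-2,3-dione, via aryl chlorooxoacetate 2 (not isolated)
Conditions: (COCl)2 (1.5 equiv), Et2O, 0 °C to reflux; evaporation, crystallisation from toluene/hexane
Reagents that add atoms: oxalyl chloride ClC(=O)C(=O)Cl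
Why: O-acylation of the phenol followed by intramolecular Friedel–Crafts acylation at the ortho carbon (two equivalent positions, each ortho and para to a benzyloxy group) closes the keto lactone, the oxalyl chloride route to benzofuran-2,3-diones, which should need no Lewis acid on a phloroglucinol-type ring.

**Step 2**
Reactants: 4 3,4-bis(benzyloxy)benzyl chloride
Product: 5 1-[3,4-bis(benzyloxy)benzyl]tetrahydrothiophen-1-ium chloride
Conditions: tetrahydrothiophene (3 equiv), MeCN, 40 °C; precipitation with Et2O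
Reagents that add atoms: tetrahydrothiophene C1CCSC1
Why: SN2 S-alkylation of the sulfide by the activated benzylic chloride should give the crystalline sulfonium salt.

**Step 3**
Reactants: 3 4,6-bis(benzyloxy)benzofuran-2,3-dione; 5 1-[3,4-bis(benzyloxy)benzyl]tetrahydrothiophen-1-ium chloride
Product: 8 methyl 4,6-bis(benzyloxy)-2-[3,4-bis(benzyloxy)phenyl]-3-hydroxy-2,3-dihydrobenzofuran-3-carboxylate (racemic), via sulfonium ylide 6 (not isolated), via spiro-epoxy lactone 7 (not isolated)
Conditions: 5, LiN(SiMe3)2 (1.0 equiv), THF, −78 °C; then 3, −78 to −30 °C; then NaOMe (0.2 equiv), MeOH, −30 °C to rt; aq. NH4Cl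
Reagents that add atoms: methanol CO
Why: Corey–Chaykovsky epoxidation at the isatin-like C3 keto carbonyl gives the spiro-epoxy lactone, methoxide then opens the aryl ester and the freed phenoxide attacks the epoxide at its 3,4-dialkoxybenzylic carbon to close the dihydrofuran ring (as in the known conversion of o-hydroxyaryl carbonyl compounds into 2,3-dihydrobenzofuran-3-ols with sulfur ylides); the relative configuration at C2 and C3 is immaterial, because C3 becomes a carbonyl in step 5 and C2 is set in step 6.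

**Step 4**
Reactants: 8 the hydroxy ester
Product: 9 {4,6-bis(benzyloxy)-2-[3,4-bis(benzyloxy)phenyl]-3-hydroxy-2,3-dihydrobenzofuran-3-yl}methanol (racemic diol)
Conditions: LiAlH4, THF, 0 °C; basic work-up
Reagents that add atoms: none
Why: Hydride reduction of the ester to the primary alcohol; the acid-sensitive tertiary benzylic carbinol is untouched under basic conditions.

**Step 5**
Reactants: 9 the diol
Product: 12 5,7-bis(benzyloxy)-2-[3,4-bis(benzyloxy)phenyl]chroman-3-one (racemic flavan-3-one), via primary mesylate 10 (not isolated), via diethylaluminium alkoxide 11 (not isolated)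
Conditions: MsCl, Et3N, CH2Cl2, −40 °C; then Et3Al (3 equiv), −78 to −20 °C; aq. KNaC4H4O6 (potassium sodium tartrate)
Reagents that add atoms: none
Why: Semipinacol (Tsuchihashi–Suzuki) ring expansion: the primary hydroxyl is mesylated selectively, Et3Al turns the tertiary hydroxyl into an aluminium alkoxide and assists departure of the mesylate, and the ring A carbon C4a shifts from C3 to the exocyclic CH2 while the C3–O bond becomes the C3 carbonyl. The closest known reaction type is the aryl-migrating one-carbon expansion of 1-substituted indan-1-ols to 2-tetralones (Tiffeneau–Demjanov and related pinacol-type shifts). One ring is formed, the six-membered ring C (O1, C2, C3, C4, C4a, C8a), by 1,2-shift of the aryl bond out of the five-membered dihydrofuran ring (O1, C2, C3, C4a, C8a), which inserts the former exocyclic carbon as C4. No stereocenter is created: C3 becomes trigonal and C2 is carried over as the racemate to be set in step 6. The step needs migration of C4a in preference to C2 (which would give the flavanone) and no ionisation of the tertiary benzylic C3–O bond (which would aromatise to the benzofuran); the first should be secured by π-participation of C4a, activated by the oxygens at C5, C7 and C8a, the second by the non-protic aluminium alkoxide conditions at low temperature.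

**Step 6**
Reactants: 12 the racemic flavan-3-one
Product: 13 (2R,3R)-5,7-bis(benzyloxy)-2-[3,4-bis(benzyloxy)phenyl]chroman-3-ol (5,7,3',4'-tetra-O-benzyl-(−)-epicatechin)
Conditions: H2 (10 atm), RuCl2[(S)-xylbinap][(S)-daipen] (1 mol %), KOtBu, i-PrOH/toluene, rt
Reagents that add atoms: none
Why: Noyori-type asymmetric hydrogenation with dynamic kinetic resolution: C2 (alpha to the ketone, benzylic, O-substituted) racemises through the enolate under KOtBu while the catalyst reduces one enantiomer from the face anti to the C2 aryl group, which should give the 2,3-cis (2R,3R) alcohol.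

**Step 7**
Reactants: 13 tetra-O-benzylepicatechin
Product: 14 (2R,3R,4S)-5,7-bis(benzyloxy)-2-[3,4-bis(benzyloxy)phenyl]-4-(2-ethoxyethoxy)chroman-3-ol
Conditions: DDQ (1.3 equiv), 2-ethoxyethanol (5 equiv), CH2Cl2, rt
Reagents that add atoms: 2-ethoxyethanol CCOCCO
Why: Established oxidative C4 functionalisation of tetra-O-benzyl flavan-3-ols: DDQ abstracts hydride from C4 (benzylic to the trioxygenated ring A) and the alcohol adds anti to the C3 hydroxyl, setting C4; plain benzyl ethers are inert to DDQ under these conditions.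

**Step 8**
Reactants: 14 the C4 ether; 15 3,4,5-tris(benzyloxy)benzoic acid
Product: 16 (2R,3R,4S)-5,7-bis(benzyloxy)-2-[3,4-bis(benzyloxy)phenyl]-4-(2-ethoxyethoxy)chroman-3-yl 3,4,5-tris(benzyloxy)benzoate
Conditions: DCC, DMAP, CH2Cl2, rt
Reagents that add atoms: none
Why: Steglich esterification of the axial C3 hydroxyl with the protected gallic acid; no stereocenter is touched.

**Step 9**
Reactants: 17 (+)-catechin
Product: 18 5,7,3',4'-tetra-O-benzyl-(+)-catechin
Conditions: BnBr, K2CO3, DMF, 0 °C to rt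
Reagents that add atoms: benzyl bromide BrCc1ccccc1
Why: Williamson benzylation of the four phenols, far more acidic than the C3 alcohol, leaves the 3-OH free; the mild carbonate base avoids C2 epimerisation.

**Step 10**
Reactants: 16 the galloylated electrophile; 18 tetra-O-benzylcatechin
Product: 19 protected dimer, (2R,3R,4R)-5,7-bis(benzyloxy)-2-[3,4-bis(benzyloxy)phenyl]-4-[(2R,3S)-5,7-bis(benzyloxy)-2-(3,4-bis(benzyloxy)phenyl)-3-hydroxychroman-8-yl]chroman-3-yl 3,4,5-tris(benzyloxy)benzoate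
Conditions: 18 (4 equiv), TMSOTf (0.2 equiv), CH2Cl2, −78 to −40 °C; Et3N quench
Reagents that add atoms: none
Why: The Lewis acid ionises the C4 ether to the C4 benzylic cation, which C8 of the catechin unit (in excess to suppress self-condensation of 16) captures in a Friedel–Crafts alkylation; attack anti to the C3 ester, reinforced by participation of the ester carbonyl, should set the 3,4-trans (4β) configuration.

**Step 11**
Reactants: 16 the galloylated electrophile; 19 the protected dimer
Product: 20 protected trimer (top and middle units 5,7,3',4'-tetra-O-benzylepicatechin 3-O-[3,4,5-tris(benzyloxy)benzoate], linked 4β→8 and 4β→8 to 5,7,3',4'-tetra-O-benzylcatechin; top 2R,3R,4R; middle 2R,3R,4S; bottom 2R,3S)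
Conditions: 19 (1.5 equiv), slow addition of 16, TMSOTf (0.2 equiv), CH2Cl2, −78 to −40 °C; Et3N quench
Reagents that add atoms: none
Why: The same cationic Friedel–Crafts coupling: the C4 cation from 16 alkylates the free C8 of the upper unit of 19, the most nucleophilic open position, again 3,4-trans; slow addition to an excess of 19 limits oligomerisation.

**Step 12**
Reactants: 20 the protected trimer
Product: 21 CNP0269915.2 (target)
Conditions: H2 (1 atm), Pd(OH)2/C, THF/MeOH/H2O, rt
Reagents that add atoms: none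
Why: Hydrogenolysis cleaves all eighteen O-benzyl ethers, while the gallate esters, the interflavan bonds and the C2–O1 bonds should be retained under neutral conditions.

**Compound list**

1 | 3,5-bis(benzyloxy)phenol | Oc1cc(OCc2ccccc2)cc(OCc2ccccc2)c1 | starting material
2 | 3,5-bis(benzyloxy)phenyl chlorooxoacetate | O=C(Cl)C(=O)Oc1cc(OCc2ccccc2)cc(OCc2ccccc2)c1 | intermediate
3 | 4,6-bis(benzyloxy)benzofuran-2,3-dione | O=C1Oc2cc(OCc3ccccc3)cc(OCc3ccccc3)c2C1=O | intermediate
4 | 3,4-bis(benzyloxy)benzyl chloride | ClCc1ccc(OCc2ccccc2)c(OCc2ccccc2)c1 | starting material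
5 | 1-[3,4-bis(benzyloxy)benzyl]tetrahydrothiophen-1-ium chloride | [Cl-].C1CC[S+](C1)Cc1ccc(OCc2ccccc2)c(OCc2ccccc2)c1 | intermediate
6 | tetrahydrothiophenium [3,4-bis(benzyloxy)phenyl]methylide | [CH-]([S+]1CCCC1)c1ccc(OCc2ccccc2)c(OCc2ccccc2)c1 | intermediate
7 | 4,6-bis(benzyloxy)-3'-[3,4-bis(benzyloxy)phenyl]spiro[benzofuran-3,2'-oxiran]-2-one (racemic) | O=C1Oc2cc(OCc3ccccc3)cc(OCc3ccccc3)c2C14OC4c1ccc(OCc2ccccc2)c(OCc2ccccc2)c1 | intermediate
8 | methyl 4,6-bis(benzyloxy)-2-[3,4-bis(benzyloxy)phenyl]-3-hydroxy-2,3-dihydrobenzofuran-3-carboxylate (racemic) | COC(=O)C1(O)C(c2ccc(OCc3ccccc3)c(OCc3ccccc3)c2)Oc2cc(OCc3ccccc3)cc(OCc3ccccc3)c21 | intermediate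
9 | {4,6-bis(benzyloxy)-2-[3,4-bis(benzyloxy)phenyl]-3-hydroxy-2,3-dihydrobenzofuran-3-yl}methanol (racemic) | OCC1(O)C(c2ccc(OCc3ccccc3)c(OCc3ccccc3)c2)Oc2cc(OCc3ccccc3)cc(OCc3ccccc3)c21 | intermediate
10 | primary mesylate of 9 | CS(=O)(=O)OCC1(O)C(c2ccc(OCc3ccccc3)c(OCc3ccccc3)c2)Oc2cc(OCc3ccccc3)cc(OCc3ccccc3)c21 | intermediate
11 | diethylaluminium alkoxide of 10 | CC[Al](CC)OC1(COS(C)(=O)=O)C(c2ccc(OCc3ccccc3)c(OCc3ccccc3)c2)Oc2cc(OCc3ccccc3)cc(OCc3ccccc3)c21 | intermediate
12 | 5,7-bis(benzyloxy)-2-[3,4-bis(benzyloxy)phenyl]chroman-3-one (racemic) | O=C1Cc2c(OCc3ccccc3)cc(OCc3ccccc3)cc2OC1c1ccc(OCc2ccccc2)c(OCc2ccccc2)c1 | intermediate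
13 | (2R,3R)-5,7-bis(benzyloxy)-2-[3,4-bis(benzyloxy)phenyl]chroman-3-ol | O[C@@H]1Cc2c(OCc3ccccc3)cc(OCc3ccccc3)cc2O[C@@H]1c1ccc(OCc2ccccc2)c(OCc2ccccc2)c1 | intermediate
14 | (2R,3R,4S)-4-(2-ethoxyethoxy) derivative of 13 | CCOCCO[C@H]1c2c(OCc3ccccc3)cc(OCc3ccccc3)cc2O[C@H](c2ccc(OCc3ccccc3)c(OCc3ccccc3)c2)[C@@H]1O | intermediate
15 | 3,4,5-tris(benzyloxy)benzoic acid | OC(=O)c1cc(OCc2ccccc2)c(OCc2ccccc2)c(OCc2ccccc2)c1 | starting material
16 | 3-O-[3,4,5-tris(benzyloxy)benzoyl] ester of 14 (2R,3R,4S) | CCOCCO[C@H]1c2c(OCc3ccccc3)cc(OCc3ccccc3)cc2O[C@H](c2ccc(OCc3ccccc3)c(OCc3ccccc3)c2)[C@@H]1OC(=O)c1cc(OCc2ccccc2)c(OCc2ccccc2)c(OCc2ccccc2)c1 | intermediate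
17 | (+)-catechin | O[C@H]1Cc2c(O)cc(O)cc2O[C@@H]1c1ccc(O)c(O)c1 | starting material
18 | 5,7,3',4'-tetra-O-benzyl-(+)-catechin | O[C@H]1Cc2c(OCc3ccccc3)cc(OCc3ccccc3)cc2O[C@@H]1c1ccc(OCc2ccccc2)c(OCc2ccccc2)c1 | intermediate
19 | protected dimer (galloylated tetra-O-benzylepicatechin unit 4β→8 tetra-O-benzylcatechin) | O=C(O[C@@H]1[C@@H](c2c(OCc4ccccc4)cc(OCc4ccccc4)c3c2O[C@H](c2ccc(OCc4ccccc4)c(OCc4ccccc4)c2)[C@@H](O)C3)c2c(OCc3ccccc3)cc(OCc3ccccc3)cc2O[C@@H]1c1ccc(OCc2ccccc2)c(OCc2ccccc2)c1)c1cc(OCc2ccccc2)c(OCc2ccccc2)c(OCc2ccccc2)c1 | intermediate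
20 | protected trimer | O=C(O[C@@H]1[C@@H](c2c(OCc4ccccc4)cc(OCc4ccccc4)c3c2O[C@H](c2ccc(OCc4ccccc4)c(OCc4ccccc4)c2)[C@@H](O)C3)c2c(OCc3ccccc3)cc(OCc3ccccc3)c([C@H]3c4c(OCc5ccccc5)cc(OCc5ccccc5)cc4O[C@H](c4ccc(OCc5ccccc5)c(OCc5ccccc5)c4)[C@@H]3OC(=O)c3cc(OCc4ccccc4)c(OCc4ccccc4)c(OCc4ccccc4)c3)c2O[C@@H]1c1ccc(OCc2ccccc2)c(OCc2ccccc2)c1)c1cc(OCc2ccccc2)c(OCc2ccccc2)c(OCc2ccccc2)c1 | intermediate
21 | CNP0269915.2 | O=C(O[C@@H]1[C@@H](c2c(O)cc(O)c3c2O[C@H](c2ccc(O)c(O)c2)[C@@H](O)C3)c2c(O)cc(O)c([C@H]3c4c(O)cc(O)cc4O[C@H](c4ccc(O)c(O)c4)[C@@H]3OC(=O)c3cc(O)c(O)c(O)c3)c2O[C@@H]1c1ccc(O)c(O)c1)c1cc(O)c(O)c(O)c1 | target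

**Step count:** 12 steps in total. Longest linear sequence: 10 steps (steps 1, 3, 4, 5, 6, 7, 8, 10, 11, 12).

**Steps most likely to fail**

Step 5. Migration of C2 may compete with that of C4a, the alkoxide may close to the spiro-epoxide, or the tertiary benzylic C–O bond may ionise with aromatisation to the benzofuran. The fallback sets out from 8 and returns at 12 by a Tiffeneau–Demjanov ring expansion. NH3 in MeOH gives the hydroxy amide F1 and LiAlH4 the amino alcohol F2. Isoamyl nitrite with AcOH in CH2Cl2 at 0 °C gives the diazonium acetate F3, whose loss of N2 drives the same 1,2-shift of C4a without a Lewis acid and gives 12.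

Step 3. The ylide may attack the lactone carbonyl with acyl transfer and ring opening instead of adding to the keto carbonyl, or the epoxide may rearrange before the phenoxide closes the ring. The fallback sets out from 3 and 4 and returns at 7 by olefination and epoxidation. PPh3 in toluene at reflux converts 4 into [3,4-bis(benzyloxy)benzyl]triphenylphosphonium chloride F4. NaN(SiMe3)2 and then 3 in THF should give, by Wittig reaction at the keto carbonyl, the 3-benzylidene lactone F5. Dimethyldioxirane in acetone at 0 °C epoxidises the exocyclic alkene to 7, which NaOMe in MeOH carries on to 8 as in step 3.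

Step 6. Epimerisation at C2 may be slow relative to reduction, or the catalyst may discriminate the ketone faces poorly, giving low enantiomeric or cis/trans purity. The fallback sets out from 12 and returns at 13 by classical resolution. LiBH(s-Bu)3 in THF at −78 °C should give the racemic 2,3-cis alcohol, that is 13 together with its (2S,3S) enantiomer F6. Esterification with (S)-2-methoxy-2-phenylacetic acid (DCC, DMAP) gives the (2R,3R) ester F7 and the (2S,3S) ester F8, which are separated by chromatography. K2CO3 in MeOH on F7 returns 13.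

**Further compounds**

F1 | step 5 | 4,6-bis(benzyloxy)-2-[3,4-bis(benzyloxy)phenyl]-3-hydroxy-2,3-dihydrobenzofuran-3-carboxamide (racemic) | NC(=O)C1(O)C(c2ccc(OCc3ccccc3)c(OCc3ccccc3)c2)Oc2cc(OCc3ccccc3)cc(OCc3ccccc3)c21
F2 | step 5 | 3-(aminomethyl)-4,6-bis(benzyloxy)-2-[3,4-bis(benzyloxy)phenyl]-2,3-dihydrobenzofuran-3-ol (racemic) | NCC1(O)C(c2ccc(OCc3ccccc3)c(OCc3ccccc3)c2)Oc2cc(OCc3ccccc3)cc(OCc3ccccc3)c21
F3 | step 5 | diazonium acetate from F2 | CC(=O)[O-].N#[N+]CC1(O)C(c2ccc(OCc3ccccc3)c(OCc3ccccc3)c2)Oc2cc(OCc3ccccc3)cc(OCc3ccccc3)c21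
F4 | step 3 | [3,4-bis(benzyloxy)benzyl]triphenylphosphonium chloride | [Cl-].c1ccc(cc1)[P+](Cc1ccc(OCc2ccccc2)c(OCc2ccccc2)c1)(c1ccccc1)c1ccccc1
F5 | step 3 | 4,6-bis(benzyloxy)-3-[3,4-bis(benzyloxy)benzylidene]benzofuran-2(3H)-one (E/Z mixture) | O=C1Oc2cc(OCc3ccccc3)cc(OCc3ccccc3)c2C1=Cc1ccc(OCc2ccccc2)c(OCc2ccccc2)c1
F6 | step 6 | (2S,3S) enantiomer of 13 | O[C@H]1Cc2c(OCc3ccccc3)cc(OCc3ccccc3)cc2O[C@H]1c1ccc(OCc2ccccc2)c(OCc2ccccc2)c1
F7 | step 6 | (S)-2-methoxy-2-phenylacetate of 13 | CO[C@@H](c1ccccc1)C(=O)O[C@@H]1Cc2c(OCc3ccccc3)cc(OCc3ccccc3)cc2O[C@@H]1c1ccc(OCc2ccccc2)c(OCc2ccccc2)c1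
F8 | step 6 | (S)-2-methoxy-2-phenylacetate of F6 | CO[C@@H](c1ccccc1)C(=O)O[C@H]1Cc2c(OCc3ccccc3)cc(OCc3ccccc3)cc2O[C@H]1c1ccc(OCc2ccccc2)c(OCc2ccccc2)c1
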